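If a charge of 0.12 M and a charge of 1.1 M lose solid substrate at the same molar pace, then that pace belongs to the dissolving rather than to the charge, and one number gives an estimate of how long the solid lasts in each flask of a plate.

| flask | solid substrate | remark | time |
|---|---|---|---|
| north-east | 0.12 M | run made earlier |  |
| north | 1.1 M | run made earlier |  |
| Monday's | 0.20 M |  | 4.0 h |
| Sunday's | 1.5 M |  | 4.0 h |
| Saturday's | 1.2 M |  | 4.0 h |
| Tuesday's | 0.80 M |  | 4.0 h |
| Friday's | 0.25 M |  | 4.0 h |

| run | time / min | target / % | solid substrate / % |
|---|---|---|---|
| north-east | 10.0 | 0.1 | 85.8 |
| north-east | 30.0 | 1.4 | 56.0 |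
| north-east | 60.0 | 8.1 | 17.6 |
| north-east | 80.0 | 16.8 | 1.8 |
| north-east | 120 | 27.8 | 0 |
| north | 25.0 | 0.6 | 97.5 |
| north | 50.0 | 0.7 | 92.1 |
| north | 80.0 | 1.0 | 90.3 |
| north | 90.0 | 2.6 | 86.9 |
| north | 120 | 2.8 | 83.8 |

(scatter of a reading: 1 percentage point)

- at the start none of the solid substrate is in solution
- what has only dissolved of solid substrate counts as not reacted
- a reading or a percentage of target counts all its forms, free or not

- the flasks put in order of amount of target, in percent of the solid substrate charged, best first, at 4.0 h (Monday's / Sunday's / Saturday's / Tuesday's / Friday's)
- the amount of target, in percent of the solid substrate charged of the flask you put first, at 4.0 h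
- the amount of target, in percent of the solid substrate charged of the flask you put last, at 4.0 h

What does the north-east run lose? Between 10.0 min and 60.0 min it falls from 85.8% to 17.6% of its charge, which is 0.00164 M/min, and I call this reading the feed rate: the fall of c(solid substrate) per minute while solid lasts.

And the north run, with its larger charge? From 25.0 min to 120 min it gives 0.00159 M/min, the same pace, so the balance reads c(solid substrate) = charge − feed rate × time, a zero-order loss.

Is what dissolves already target? No, because at 80.0 min the north-east run holds 1.8% solid and 16.8% target, which leaves 81.4% of its charge in solution as something else.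

Then what does the balance say of the new flasks? It puts the end of the solid in Monday's at 2.04 h and in Friday's at 2.55 h, both before the reading, whereas for 4.0 h it reckons 49.1% of the charge dissolved in Tuesday's, 32.7% in Saturday's and 26.2% in Sunday's.

But is a dissolved share a yield? No, it is a ceiling on target, and in both runs the target readings lag behind it, so I commit to an order and to no figure: Monday's before Friday's, since the balance has its solid in solution sooner, then Tuesday's, Saturday's and Sunday's by falling reckoned share.

The forecast gives the same order, Monday's > Friday's > Tuesday's > Saturday's > Sunday's, with 50% on top and 9.2% at the bottom, on the ground that “This suggests zero-order consumption from a saturated solution while solid remains”.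

The flasks give Monday's > Friday's > Tuesday's > Saturday's > Sunday's, with 44.9% in Monday's, 5.1 percentage points under the forecast, and 7.86% in Sunday's.

    intermediate B ⇌ intermediate C (K = 0.320, k = 0.0310 /min)
    crystals ⇌ target, rate k2*(cs2 - [target]) while solid is left; crystals form when [target] > cs2 (solubility = 0.150 M, k = 0.590 /min)
    starting material ⇌ intermediate B (K = 0.950, k = 0.0140 /min)
    target → over-reaction product (k = 2.00 × 10⁻⁵ /min)
    intermediate A → target (k = 0.0470 /min)
    intermediate B ⇌ intermediate D (K = 0.410, k = 0.00320 /min)
    starting material ⇌ intermediate A (K = 0.410, k = 0.0120 /min)
    solid substrate ⇌ starting material, rate k8*(cs8 - [starting material]) while solid is left; crystals form when [starting material] > cs8 (solubility = 0.330 M, k = 0.00560 /min)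
    intermediate C ⇌ intermediate E (K = 10.0, k = 0.00140 /min)

Monday's reckoned run-out time of 2.04 h is about twice the 0.96 h half-life of starting material by the forward rate of its conversion into intermediate A at 1.01 h, and in Monday's the dissolving has 93% of its turnover up to the asked time behind it at 2.00 h, while at 4.00 h Monday's holds 17.6% starting material and 19.9% intermediate B beside its 44.9% target. For Sunday's the feed rate reckons 26.2% of the charge dissolved by 4.00 h, and Sunday's, with 76.9% solid substrate standing, has dissolved 23.1%.

The runs stem from a simulated flask on assumed constants, noise included.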